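**Retrosynthetic overview**

1. Flavonoid locants are used (ring A: phloroglucinol ring carrying O1 and C4; ring B: guaiacyl ring on C2; ring C: pyranone). The last step only removes two MOM ethers.
2. Key disconnection: C2–C3 of ring C. The precursor is an achiral α-ketol aryl benzyl ether in which O1–C2 already exists; oxidising ring B to a para-quinone methide makes C2 electrophilic, and a chiral dinuclear zinc enediolate at C3 closes ring C and sets C2 and C3 together.
3. Enabling feature: the free 4'-OH of ring B is para to the benzylic carbon C2, so C2 can become the exocyclic carbon of a quinone methide that still bears O1; C3 lies between its own hydroxyl and the C4 ketone on the ortho-oxygenated ring A, a chelating ketol donor.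
4. The ketol ether comes from the ring A acetophenone with its 2-OH free, by Mitsunobu etherification with silyl-protected vanillyl alcohol and Rubottom oxidation of the methyl ketone.
5. Ring A block: C-prenylation of 2,4,6-trihydroxyacetophenone, then selective bis-MOM protection. Ring B block: vanillin. Rings A and B are bought; ring C is the only ring formed.

Key step: step 8

The enantiomer of ProPhenol that gives the (2R,3R) series is used in step 8; the sense of induction has to be confirmed on the first run.

**Route**

Step 1
Reactants: 1 2,4,6-trihydroxyacetophenone; 2 prenyl bromide (1-bromo-3-methylbut-2-ene)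
Product: 3 1-[2,4,6-trihydroxy-3-(3-methylbut-2-en-1-yl)phenyl]ethan-1-one
Conditions: DBU (1.1 equiv), THF, 0 °C to rt
Reagents that add atoms: none
Why: Base-mediated C-alkylation of the phloroglucinol-type phenoxide (C-prenylation); the two free ring carbons of 1 are equivalent, so a single mono-C-prenyl isomer can form, and DBU in THF should favour carbon over oxygen attack.

Step 2
Reactants: 3 1-[2,4,6-trihydroxy-3-(3-methylbut-2-en-1-yl)phenyl]ethan-1-one
Product: 4 1-[2-hydroxy-4,6-bis(methoxymethoxy)-3-(3-methylbut-2-en-1-yl)phenyl]ethan-1-one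
Conditions: MOMCl (2.2 equiv), iPr2NEt, CH2Cl2, 0 °C
Reagents that add atoms: chloromethyl methyl ether (MOMCl), COCCl
Why: MOM ether formation (O-alkylation with an α-chloro ether) should take the para hydroxyl and the less hindered ortho hydroxyl, leaving free the hydroxyl that is flanked by the prenyl and acetyl groups and hydrogen-bonded to the carbonyl, which is the oxygen that becomes O1.

Step 3
Reactants: 5 vanillin (4-hydroxy-3-methoxybenzaldehyde)
Product: 6 4-[(tert-butyldimethylsilyl)oxy]-3-methoxybenzaldehyde
Conditions: TBSCl, imidazole, CH2Cl2, rt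
Reagents that add atoms: tert-butyldimethylsilyl chloride (TBSCl), CC(C)(C)[Si](C)(C)Cl
Why: Imidazole-promoted silylation of the phenol; the aryl silyl ether masks the ring B hydroxyl until just before the key step and comes off with fluoride without touching MOM ethers.

Step 4
Reactants: 6 4-[(tert-butyldimethylsilyl)oxy]-3-methoxybenzaldehyde
Product: 7 {4-[(tert-butyldimethylsilyl)oxy]-3-methoxyphenyl}methanol
Conditions: NaBH4, THF/MeOH, 0 °C
Reagents that add atoms: none
Why: Hydride reduction of the aldehyde to the primary benzylic alcohol; nothing else in 6 is reducible under these conditions.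

Step 5
Reactants: 4 1-[2-hydroxy-4,6-bis(methoxymethoxy)-3-(3-methylbut-2-en-1-yl)phenyl]ethan-1-one; 7 {4-[(tert-butyldimethylsilyl)oxy]-3-methoxyphenyl}methanol
Product: 8 1-[2-({4-[(tert-butyldimethylsilyl)oxy]-3-methoxyphenyl}methoxy)-4,6-bis(methoxymethoxy)-3-(3-methylbut-2-en-1-yl)phenyl]ethan-1-one
Conditions: PPh3, DIAD, THF, 0 °C to rt
Reagents that add atoms: none
Why: Mitsunobu etherification: the chelated phenol of 4 is acidic enough to protonate the betaine and is alkylated by the primary benzylic oxyphosphonium ion under neutral conditions that spare the aryl silyl ether, the MOM ethers and the prenyl group; this forms the O1–C2 bond.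

Step 6
Reactants: 8 1-[2-({4-[(tert-butyldimethylsilyl)oxy]-3-methoxyphenyl}methoxy)-4,6-bis(methoxymethoxy)-3-(3-methylbut-2-en-1-yl)phenyl]ethan-1-one
Product: 9 trimethylsilyl enol ether of 8, ({1-[2-({4-[(tert-butyldimethylsilyl)oxy]-3-methoxyphenyl}methoxy)-4,6-bis(methoxymethoxy)-3-(3-methylbut-2-en-1-yl)phenyl]ethenyl}oxy)trimethylsilane
Conditions: LiN(SiMe3)2, Me3SiCl, THF, −78 °C; non-aqueous work-up (pentane, filtration)
Reagents that add atoms: chlorotrimethylsilane (Me3SiCl), C[Si](C)(C)Cl
Why: Kinetic deprotonation of the methyl ketone, the only enolisable position, with in-situ O-silylation (silyl enol ether formation).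

Step 7
Reactants: 9 trimethylsilyl enol ether of 8
Product: 11 2-hydroxy-1-{2-[(4-hydroxy-3-methoxyphenyl)methoxy]-4,6-bis(methoxymethoxy)-3-(3-methylbut-2-en-1-yl)phenyl}ethan-1-one, via α-trimethylsilyloxy ketone 10 (not isolated)
Conditions: mCPBA (1.0 equiv), CH2Cl2, −40 °C; then Bu4NF/AcOH (1:1), THF, 0 °C
Reagents that add atoms: 3-chloroperbenzoic acid (mCPBA), OOC(=O)c1cccc(Cl)c1
Why: Rubottom oxidation: the peracid should epoxidise the very electron-rich silyl enol ether faster than the trisubstituted prenyl alkene at low temperature and silyl migration then gives 10, after which acetic-acid-buffered fluoride removes both silyl groups without leaving ring B as a free phenoxide that could expel the ring A aryloxide.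

Step 8
Reactants: 11 2-hydroxy-1-{2-[(4-hydroxy-3-methoxyphenyl)methoxy]-4,6-bis(methoxymethoxy)-3-(3-methylbut-2-en-1-yl)phenyl}ethan-1-one
Product: 13 (2R,3R)-3-hydroxy-2-(4-hydroxy-3-methoxyphenyl)-5,7-bis(methoxymethoxy)-8-(3-methylbut-2-en-1-yl)-2,3-dihydro-4H-chromen-4-one, via para-quinone methide 12 (not isolated)
Conditions: Ag2O (1.5 equiv), 4 Å MS, CH2Cl2, 0 °C, dark; filtration under Ar into Et2Zn (20 mol %)/ProPhenol (10 mol %, the antipode that gives (2R,3R)-13; 2,6-bis{[2-(hydroxydiphenylmethyl)pyrrolidin-1-yl]methyl}-4-methylphenol), 4 Å MS, THF, −20 °C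
Reagents that add atoms: none
Why: Proposed new method: Ag2O (monovalent silver) removes two electrons and two protons from the only free phenol, the 4'-OH of ring B, and so turns the para-hydroxybenzyl ether into the para-quinone methide 12, whose exocyclic carbon is C2 and still carries O1; the dinuclear zinc alkoxide then converts the α-ketol into a chelated (Z)-zinc enediolate whose C3 adds to C2 in a 1,6-conjugate addition that rearomatises ring B. The closest known reaction types are the dinuclear-zinc–ProPhenol direct aldol, Mannich and Michael additions of ortho-alkoxy α-hydroxyacetophenones and the catalytic enantioselective 1,6-additions of enolates to para-quinone methides; the intramolecular closure onto an oxygen-substituted quinone methide made by in-flask oxidation is the untested part. Ring C closes by a 6-(enolendo)-exo-trig attack through a half-chair. C3 is set by the chiral zinc pocket, which must leave the Re face of C3 of the enediolate open to C2; C2 is set by the ring, because the chelate holds the C3 oxygen syn to the C4 oxygen (pseudo-equatorial in the half-chair) and the quinoid ring B also takes the pseudo-equatorial place, which gives the trans (2R,3R) product, also the more stable epimer. The step needs carbon rather than oxygen attack by the ketol and no uncatalysed racemic closure: O-attack gives only a reversible seven-membered acetal while C-attack is driven by aromatisation of ring B, the neutral ketol does not enolise until the zinc base is added, and the MOM ethers keep the ring A phenols out of both the oxidation and the metal binding.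

Step 9
Reactants: 13 (2R,3R)-3-hydroxy-2-(4-hydroxy-3-methoxyphenyl)-5,7-bis(methoxymethoxy)-8-(3-methylbut-2-en-1-yl)-2,3-dihydro-4H-chromen-4-one
Product: 14 (2R,3R)-3,5,7-trihydroxy-2-(4-hydroxy-3-methoxyphenyl)-8-(3-methylbut-2-en-1-yl)-2,3-dihydro-4H-chromen-4-one
Conditions: 3 M HCl (aq), MeOH, 45 °C
Reagents that add atoms: none
Why: Acid-catalysed acetal solvolysis (MOM cleavage) under the mild methanolic conditions usual for prenylated flavanones; the trans dihydroflavonol is the stable epimer and neither stereocentre should be touched by dilute acid at this temperature.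

**Compound list**

1 | 2,4,6-trihydroxyacetophenone | CC(=O)c1c(O)cc(O)cc1O | starting material
2 | prenyl bromide (1-bromo-3-methylbut-2-ene) | CC(C)=CCBr | starting material
3 | 1-[2,4,6-trihydroxy-3-(3-methylbut-2-en-1-yl)phenyl]ethan-1-one | CC(=O)c1c(O)cc(O)c(CC=C(C)C)c1O | intermediate
4 | 1-[2-hydroxy-4,6-bis(methoxymethoxy)-3-(3-methylbut-2-en-1-yl)phenyl]ethan-1-one | CC(=O)c1c(OCOC)cc(OCOC)c(CC=C(C)C)c1O | intermediate
5 | vanillin (4-hydroxy-3-methoxybenzaldehyde) | COc1cc(C=O)ccc1O | starting material
6 | 4-[(tert-butyldimethylsilyl)oxy]-3-methoxybenzaldehyde | COc1cc(C=O)ccc1O[Si](C)(C)C(C)(C)C | intermediate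
7 | {4-[(tert-butyldimethylsilyl)oxy]-3-methoxyphenyl}methanol | COc1cc(CO)ccc1O[Si](C)(C)C(C)(C)C | intermediate
8 | 1-[2-({4-[(tert-butyldimethylsilyl)oxy]-3-methoxyphenyl}methoxy)-4,6-bis(methoxymethoxy)-3-(3-methylbut-2-en-1-yl)phenyl]ethan-1-one | CC(=O)c1c(OCOC)cc(OCOC)c(CC=C(C)C)c1OCc1ccc(O[Si](C)(C)C(C)(C)C)c(OC)c1 | intermediate
9 | trimethylsilyl enol ether of 8 | C=C(O[Si](C)(C)C)c1c(OCOC)cc(OCOC)c(CC=C(C)C)c1OCc1ccc(O[Si](C)(C)C(C)(C)C)c(OC)c1 | intermediate
10 | α-trimethylsilyloxy ketone, 1-[aryl of 8]-2-[(trimethylsilyl)oxy]ethan-1-one (formed in the flask) | C[Si](C)(C)OCC(=O)c1c(OCOC)cc(OCOC)c(CC=C(C)C)c1OCc1ccc(O[Si](C)(C)C(C)(C)C)c(OC)c1 | intermediate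
11 | 2-hydroxy-1-{2-[(4-hydroxy-3-methoxyphenyl)methoxy]-4,6-bis(methoxymethoxy)-3-(3-methylbut-2-en-1-yl)phenyl}ethan-1-one | OCC(=O)c1c(OCOC)cc(OCOC)c(CC=C(C)C)c1OCc1ccc(O)c(OC)c1 | intermediate
12 | para-quinone methide, 4-{[2-(2-hydroxyacetyl)-3,5-bis(methoxymethoxy)-6-(3-methylbut-2-en-1-yl)phenoxy]methylidene}-2-methoxycyclohexa-2,5-dien-1-one, either geometry of the exocyclic double bond (formed in the flask) | COC1=CC(=COc2c(CC=C(C)C)c(OCOC)cc(OCOC)c2C(=O)CO)C=CC1=O | intermediate
13 | (2R,3R)-3-hydroxy-2-(4-hydroxy-3-methoxyphenyl)-5,7-bis(methoxymethoxy)-8-(3-methylbut-2-en-1-yl)-2,3-dihydro-4H-chromen-4-one | COc1cc([C@H]2Oc3c(CC=C(C)C)c(OCOC)cc(OCOC)c3C(=O)[C@@H]2O)ccc1O | intermediate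
14 | (2R,3R)-3,5,7-trihydroxy-2-(4-hydroxy-3-methoxyphenyl)-8-(3-methylbut-2-en-1-yl)-2,3-dihydro-4H-chromen-4-one | COc1cc([C@H]2Oc3c(CC=C(C)C)c(O)cc(O)c3C(=O)[C@@H]2O)ccc1O | target

**Step count and risks**

Total step count: 9. Longest linear sequence: 7 steps (1 → 3 → 4 → 8 → 9 → 11 → 13 → 14; the branch from vanillin 5 through 6 and 7 to 8 and on to 14 is equally long).

Steps most likely to fail:

1. Step 8 (proposed new method). What may go wrong:
   - radical coupling at the free ring B position ortho to the phenol, or oxidation of the ketol, instead of clean two-electron oxidation;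
   - loss of ring B when adventitious water adds to the quinone methide and the ring A aryloxide is expelled;
   - closure through the ketol oxygen;
   - slow turnover because the zinc ends on the ring B phenoxide of the product;
   - poor facial selectivity on the di-ortho-substituted ketol;
   - base-induced reopening of O1–C2 through the ring B phenoxide, which would erode configurational purity.

   Fallback (known chemistry; here the C2–C3 bond comes from an aldol condensation): it sets out from 4 and 5 and comes back to the route at 14. The remaining phenol of 4 is capped (MOMCl, NaH, DMF) to give 1-[2,4,6-tris(methoxymethoxy)-3-(3-methylbut-2-en-1-yl)phenyl]ethan-1-one F1. Vanillin 5 is converted (MOMCl, iPr2NEt) into 3-methoxy-4-(methoxymethoxy)benzaldehyde F2. Claisen–Schmidt condensation of the two (KOH, EtOH) should give the (E)-chalcone F3. Juliá–Colonna epoxidation (poly-L-leucine, urea–H2O2, DBU, THF), a nucleophilic epoxidation that leaves the prenyl alkene alone, should give the (αR,βS)-epoxy ketone F4. HCl in MeOH then removes the four MOM groups, and the freed 2'-hydroxyl opens the epoxide at the benzylic carbon with inversion to give the trans dihydroflavonol 14.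

2. Step 7. What may go wrong: epoxidation of the prenyl double bond in competition with the enol ether; and, during desilylation, 1,6-elimination of the ring A aryloxide from the 4-hydroxybenzyl phenoxide.

   Fallback: it sets out from 8 and comes back at 11. The potassium enolate of 8 (KN(SiMe3)2, THF, −78 °C) is oxidised with 2-(phenylsulfonyl)-3-phenyloxaziridine, an oxygen-transfer reagent that reacts with enolates but not with isolated alkenes, to give the silyl-protected ketol 1-[2-({4-[(tert-butyldimethylsilyl)oxy]-3-methoxyphenyl}methoxy)-4,6-bis(methoxymethoxy)-3-(3-methylbut-2-en-1-yl)phenyl]-2-hydroxyethan-1-one F5. The aryl silyl ether is then cleaved with KHF2 in MeOH at rt, a weakly acidic fluoride source that never builds up the phenoxide, to give 11.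

3. Step 5. What may go wrong: sluggish activation of the hindered, hydrogen-bonded phenol; and alkylation of the reduced azodicarboxylate by the electron-rich benzylic oxyphosphonium ion.

   Fallback: it sets out from 7 and comes back at 8. Alcohol 7 is converted (CBr4, PPh3, CH2Cl2, 0 °C) into [4-(bromomethyl)-2-methoxyphenoxy](tert-butyl)dimethylsilane F6, and phenol 4 is alkylated with it in a Williamson etherification (K2CO3, dry acetone, 50 °C) to give 8.

**Further compounds**

F1 | step 8 | 1-[2,4,6-tris(methoxymethoxy)-3-(3-methylbut-2-en-1-yl)phenyl]ethan-1-one | CC(=O)c1c(OCOC)cc(OCOC)c(CC=C(C)C)c1OCOC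
F2 | step 8 | 3-methoxy-4-(methoxymethoxy)benzaldehyde | COCOc1ccc(C=O)cc1OC
F3 | step 8 | (E)-3-[3-methoxy-4-(methoxymethoxy)phenyl]-1-[2,4,6-tris(methoxymethoxy)-3-(3-methylbut-2-en-1-yl)phenyl]prop-2-en-1-one | COCOc1ccc(/C=C/C(=O)c2c(OCOC)cc(OCOC)c(CC=C(C)C)c2OCOC)cc1OC
F4 | step 8 | {(2R,3S)-3-[3-methoxy-4-(methoxymethoxy)phenyl]oxiran-2-yl}[2,4,6-tris(methoxymethoxy)-3-(3-methylbut-2-en-1-yl)phenyl]methanone | COCOc1ccc([C@@H]2O[C@H]2C(=O)c2c(OCOC)cc(OCOC)c(CC=C(C)C)c2OCOC)cc1OC
F5 | step 7 | 1-[2-({4-[(tert-butyldimethylsilyl)oxy]-3-methoxyphenyl}methoxy)-4,6-bis(methoxymethoxy)-3-(3-methylbut-2-en-1-yl)phenyl]-2-hydroxyethan-1-one | OCC(=O)c1c(OCOC)cc(OCOC)c(CC=C(C)C)c1OCc1ccc(O[Si](C)(C)C(C)(C)C)c(OC)c1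
F6 | step 5 | [4-(bromomethyl)-2-methoxyphenoxy](tert-butyl)dimethylsilane | COc1cc(CBr)ccc1O[Si](C)(C)C(C)(C)C
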